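At 20 h per flask and with the starting material held at 20 mM, we have to decide how much partner to charge in the next run.

    partner → decomposition product (k1 = 6.2 × 10⁻⁶ min⁻¹)
    partner + loose pair → isomer of the product (k2 = 560 L mol⁻¹ min⁻¹)
    tight pair ⇌ loose pair (K3 = 2.0, k3 = 1.5 min⁻¹)
    partner + tight pair → target (k4 = 94 L mol⁻¹ min⁻¹)
    tight pair → decomposed reagent (k5 = 0.013 min⁻¹)
    starting material ⇌ tight pair (K6 = 0.054, k6 = 0.0055 min⁻¹)

all flasks: starting material 20 mM; time 20 h
- gamma: partner 2.50 mM
- theta: partner 8.00 mM
- epsilon: partner 25.0 mM
- alpha: partner 80.0 mM
- zeta: partner 200 mM

- "hardly changes" means that all values lie within two and a half points (for a concentration: within two and a half percent of the largest)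
- run time (gamma): 20 h

- amount of target at the end, in percent of the starting material charged for gamma, theta, epsilon, alpha, zeta, in this order
- the course of these numbers from the first flask to the last (rises, then falls / falls all the way / rises all the way / falls, then rises / hardly changes)

We follow one molecule. The starting material opens to the tight pair with a forward half-life of 2.10 h, so if each tight pair is carried onward, 0.136% of the starting material stands at the end. At the zeta charge, a tight pair reaches a fork. It goes to target at 18.8 min⁻¹ and to the loose pair at 1.5 min⁻¹, and these together are faster than falling back at 0.102 min⁻¹ and decomposing at 0.013 min⁻¹. A loose pair in zeta meets partner at 112 min⁻¹ and returns at 0.750 min⁻¹, so we count that slip as lost to the isomer.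

The fork in zeta therefore comes down to one quantity, the even-split level of partner, k3/k4, at which a tight pair is as likely to become target as to slip: 16.0 mM. While a slip counts as lost, the chance of target is c(partner)/(c(partner) + even-split level). Each converted molecule costs one partner, so a full conversion takes 20 mM from the charge. This gives 92.6% at the start of zeta and 91.9% at its end. The yield we commit to is that chance averaged over the partner spent: the amount spent, less the even-split level times the logarithm of the ratio of c(partner) + even-split level at start and at end, all divided by the amount spent, which for zeta gives 0.922. For alpha, the same reckoning gives 83.4% falling to 79.0%, with an average of 0.814. In theta, as in gamma, partner is the limiting reagent and lies below the even-split level, so theta opens at a chance of just 33.4%. The chance climbs with c(partner), so from gamma to zeta we expect a course that rises all the way. We therefore charge the zeta level, paying in partner for a higher chance.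

The forecast gives 1.8%, 9.8%, 48.5%, 81% and 92%, a course that rises all the way, since “more partner steadily favours the target”.

The flasks give 1.82%, 9.76%, 48.7%, 81.4% and 92.1%, a course that rises all the way. In zeta, the step from tight to loose pair is the main reason for the shortfall: without it the yield is 99.8%, not 92.1%. The partner left in zeta, 179 mM, gives a closing chance of 91.8%, and the reading, gathered over the whole run, stands just above it. In alpha, the partner left, 59.6 mM, gives a closing chance of 78.9%, and the whole-run reading stands higher, at 81.4%.

The constants used here are made up; the result is computed.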